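## Retrosynthetic overview

1. Target 25 ← bis-silyl ether 24 ← ketone 23 (methylenation, then desilylation); 23 ← ring Weinreb amide 13 + side-chain Grignard reagent 22, joined at the bond between the ring-bound carbonyl carbon and the first chain CH2.
2. Ring numbering: C1 carbinol, C3 CHCl, C4 C(CH3)Br. The strategy rests on this feature of the cyclohexane ring: the tertiary C1 oxygen is homoallylic to and cis (syn-diaxial) with the chlorine on secondary C3, and the bromine on quaternary C4 is trans to that chlorine. A titanium centre carried by the C1 oxygen can therefore pass chloride to C3 of a bromonium ion bridging C3 and C4, so 11 ← cyclohexenyl hydroxy ester 9 in one step.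
3. 9 ← aldehyde 6, the enantioselective Diels–Alder adduct of isoprene 5 and 2-(4-methoxybenzoyloxy)acrolein 4 (sets C1); 4 ← dioxanone 1.
4. Side chain: iodide 21 ← (R)-allylic alcohol 18 ← CBS reduction of isopropenyl ketone 17 ← aldehyde 14 + isopropenylmagnesium bromide 15.
5. Ring order: the only ring (the cyclohexene) is closed first by the cycloaddition, then bromochlorinated, then the chain is attached, and the exocyclic methylene is made last.

Key step: step 7

Assumption: the (S)-1,1'-binaphthyl-2,2'-diamine salt is taken to give the S adduct 6 in step 3; should a first run show the opposite sense, the (R)-diamine is used and the route is otherwise unchanged.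

## Route

Step 1
Reactants: 1 2,2-dimethyl-1,3-dioxan-5-one
Product: 3 2,2-dimethyl-4H-1,3-dioxin-5-yl 4-methoxybenzoate, via potassium enolate 2 (not isolated)
Conditions: KN(SiMe3)2, THF, −78 °C; then 4-MeOC6H4COCl, −78 → 0 °C
Reagents that add atoms: 4-methoxybenzoyl chloride, COc1ccc(cc1)C(Cl)=O
Why: O-acylation of a potassium enolate by an aroyl chloride (enol ester formation) should prevail in THF, and the symmetric ketone raises no regiochemical question.

Step 2
Reactants: 3 2,2-dimethyl-4H-1,3-dioxin-5-yl 4-methoxybenzoate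
Product: 4 2-(4-methoxybenzoyloxy)acrolein
Conditions: toluene, 110 °C, N2 sweep (acetone removed); used at once
Reagents that add atoms: none
Why: Thermal retro-hetero-Diels–Alder cleavage of the 4H-1,3-dioxin expels acetone and leaves the 2-acyloxy enal, and removal of acetone drives the cycloreversion to completion.

Step 3
Reactants: 4 2-(4-methoxybenzoyloxy)acrolein; 5 isoprene
Product: 6 (S)-1-formyl-4-methylcyclohex-3-en-1-yl 4-methoxybenzoate
Conditions: (S)-1,1'-binaphthyl-2,2'-diamine (10 mol%), Tf2NH (19 mol%), isoprene (3 equiv), EtCN, −40 °C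
Reagents that add atoms: none
Why: Catalytic enantioselective Diels–Alder reaction through the aldiminium ion formed from the enal and the chiral primary ammonium salt; the binaphthyl shields one face of the dienophile so that quaternary C1 should form as S, and the 2-methyl group of the diene directs the para (1,4) regiochemistry.

Step 4
Reactants: 6 (S)-1-formyl-4-methylcyclohex-3-en-1-yl 4-methoxybenzoate
Product: 7 (S)-1-(4-methoxybenzoyloxy)-4-methylcyclohex-3-ene-1-carboxylic acid
Conditions: NaClO2, NaH2PO4, 2-methyl-2-butene (excess), tBuOH/H2O, 0 °C → rt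
Reagents that add atoms: sodium chlorite, [Na+].[O-]Cl=O
Why: Pinnick oxidation of a non-enolisable aldehyde, with excess 2-methyl-2-butene taking up HOCl before it can add to the ring alkene; C1 is not touched.

Step 5
Reactants: 7 (S)-1-(4-methoxybenzoyloxy)-4-methylcyclohex-3-ene-1-carboxylic acid
Product: 8 methyl (S)-1-(4-methoxybenzoyloxy)-4-methylcyclohex-3-ene-1-carboxylate
Conditions: MeI, K2CO3, DMF, rt
Reagents that add atoms: iodomethane, CI
Why: SN2 O-methylation of the carboxylate (esterification) is unhindered and leaves the aryl ester and the alkene alone.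

Step 6
Reactants: 8 methyl (S)-1-(4-methoxybenzoyloxy)-4-methylcyclohex-3-ene-1-carboxylate
Product: 9 methyl (S)-1-hydroxy-4-methylcyclohex-3-ene-1-carboxylate
Conditions: K2CO3, MeOH, rt
Reagents that add atoms: none
Why: Base-catalysed transesterification (methanolysis) of the aryl ester, in which the α-ester makes the tertiary alkoxide a good leaving group, exchange at the methyl ester is degenerate, and no bond to C1 is broken.

Step 7
Reactants: 9 methyl (S)-1-hydroxy-4-methylcyclohex-3-ene-1-carboxylate
Product: 11 methyl (1S,3S,4S)-4-bromo-3-chloro-1-hydroxy-4-methylcyclohexane-1-carboxylate, via titanium alkoxide 10 (not isolated)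
Conditions: ClTi(OiPr)3 (1.2 equiv), CH2Cl2/hexane, rt, 30 min; then N-bromosuccinimide (1.1 equiv), −20 °C; aq. NaHCO3
Reagents that add atoms: chlorotitanium triisopropoxide, CC(C)O[Ti](Cl)(OC(C)C)OC(C)C; N-bromosuccinimide, BrN1C(=O)CCC1=O
Why: Proposed new method: alkoxide exchange places ClTi(OiPr)2 on the C1 oxygen with the ester carbonyl chelating (10), N-bromosuccinimide then forms bromonium ions reversibly on both faces of the C3=C4 bond, and only the ion anti to the axial C1–O–Ti unit is consumed, because the titanium-bound chloride reaches C3 on the oxygen face through a six-membered array (Cl–Ti–O–C1–C2–C3) and opens the ion in the trans-diaxial sense. The closest known reaction type is the hydroxyl-directed bromochlorination of allylic alcohols with ClTi(OiPr)3 and N-bromosuccinimide, in which a tetravalent titanium alkoxide passes chloride to a bromonium ion; the extension is to a cyclic tertiary homoallylic alcohol. No ring is closed, the step only adds bromine to C4 and chlorine to C3 anti across the ring alkene. C3 (S) is controlled by chloride delivery from the C1 oxygen, which puts chlorine cis to that oxygen, and C4 (S) by the anti opening, which leaves bromine trans to chlorine, so both centres are relayed from C1. The step needs chloride at the secondary carbon against the Markovnikov preference for tertiary C4 and on one face only, and the tether from the C1 alkoxide secures both, helped by the fact that axial attack at C3 in the half-chair with axial oxygen is also the trans-diaxial (Fürst–Plattner) mode. The substrate offers a single alkene, an ester that holds titanium without acting as a nucleophile, and a C1 oxygen whose own nucleophilicity toward C4 is tempered by binding to titanium.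

Step 8
Reactants: 11 methyl (1S,3S,4S)-4-bromo-3-chloro-1-hydroxy-4-methylcyclohexane-1-carboxylate
Product: 12 (1S,3S,4S)-4-bromo-3-chloro-1-hydroxy-N-methoxy-N,4-dimethylcyclohexane-1-carboxamide
Conditions: MeONHMe·HCl, iPrMgCl, THF, −20 °C; aq. NH4Cl
Reagents that add atoms: N,O-dimethylhydroxylamine hydrochloride, CNOC.Cl
Why: Weinreb amide formation by aminolysis of the ester with ClMgN(OMe)Me made in the flask; the aluminium-amide variant is avoided because AlMe3 ionises and methylates tertiary bromides, and at −20 °C the magnesium amide should be too weak a base to eliminate HBr or HCl.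

Step 9
Reactants: 12 (1S,3S,4S)-4-bromo-3-chloro-1-hydroxy-N-methoxy-N,4-dimethylcyclohexane-1-carboxamide
Product: 13 (1S,3S,4S)-4-bromo-3-chloro-N-methoxy-N,4-dimethyl-1-(trimethylsilyloxy)cyclohexane-1-carboxamide
Conditions: 1-(trimethylsilyl)imidazole, CH2Cl2, rt
Reagents that add atoms: 1-(trimethylsilyl)imidazole, C[Si](C)(C)n1ccnc1
Why: Silylation of the tertiary hydroxyl by a strong neutral silyl donor masks the acidic proton before the organometallic step without exposing the halides to acid or base.

Step 10
Reactants: 14 3-(tert-butyldimethylsilyloxy)propanal; 15 isopropenylmagnesium bromide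
Product: 16 rac-5-(tert-butyldimethylsilyloxy)-2-methylpent-1-en-3-ol
Conditions: THF, −78 → 0 °C; H2O/aq. NH4Cl
Reagents that add atoms: none
Why: Grignard 1,2-addition to the aldehyde gives the racemic allylic alcohol, whose stereocentre is erased in the next step.

Step 11
Reactants: 16 rac-5-(tert-butyldimethylsilyloxy)-2-methylpent-1-en-3-ol
Product: 17 5-(tert-butyldimethylsilyloxy)-2-methylpent-1-en-3-one
Conditions: Dess–Martin periodinane, NaHCO3, CH2Cl2, 0 °C
Reagents that add atoms: none
Why: Dess–Martin oxidation under buffered, near-neutral conditions should give the isopropenyl ketone without β-elimination of the silyloxy group.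

Step 12
Reactants: 17 5-(tert-butyldimethylsilyloxy)-2-methylpent-1-en-3-one
Product: 18 (R)-5-(tert-butyldimethylsilyloxy)-2-methylpent-1-en-3-ol
Conditions: (S)-Me-CBS oxazaborolidine [(S)-1-methyl-3,3-diphenyltetrahydro-1H,3H-pyrrolo[1,2-c][1,3,2]oxazaborole] (10 mol%), BH3·SMe2, THF, −30 °C; MeOH quench
Reagents that add atoms: none
Why: CBS reduction in which the isopropenyl group acts as the large and the CH2CH2OSi chain as the small substituent, so that the (S)-oxazaborolidine should deliver hydride to the face that gives the R carbinol (the sense of acetophenone to (R)-1-phenylethanol), by 1,2-reduction only.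

Step 13
Reactants: 18 (R)-5-(tert-butyldimethylsilyloxy)-2-methylpent-1-en-3-ol
Product: 19 (R)-3,5-bis(tert-butyldimethylsilyloxy)-2-methylpent-1-ene
Conditions: TBSCl, imidazole, DMF, rt
Reagents that add atoms: tert-butyldimethylsilyl chloride, CC(C)(C)[Si](C)(C)Cl
Why: Imidazole-promoted silylation of the secondary allylic alcohol proceeds at oxygen and leaves the carbinol configuration untouched.

Step 14
Reactants: 19 (R)-3,5-bis(tert-butyldimethylsilyloxy)-2-methylpent-1-ene
Product: 20 (R)-3-(tert-butyldimethylsilyloxy)-4-methylpent-4-en-1-ol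
Conditions: (±)-camphor-10-sulfonic acid (10 mol%), MeOH/CH2Cl2 1:1, −10 °C
Reagents that add atoms: none
Why: Acid-catalysed methanolysis of a silyl ether is much faster at the unhindered primary position than at the secondary one flanked by the isopropenyl group, so the reaction is stopped once 19 is consumed.

Step 15
Reactants: 20 (R)-3-(tert-butyldimethylsilyloxy)-4-methylpent-4-en-1-ol
Product: 21 (R)-tert-butyl[(5-iodo-2-methylpent-1-en-3-yl)oxy]dimethylsilane
Conditions: I2, PPh3, imidazole, CH2Cl2, 0 °C → rt
Reagents that add atoms: iodine, II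
Why: Appel-type iodination, an SN2 displacement of the alkoxyphosphonium by iodide at the primary carbon, two atoms away from the stereocentre.

Step 16
Reactants: 21 (R)-tert-butyl[(5-iodo-2-methylpent-1-en-3-yl)oxy]dimethylsilane; 13 (1S,3S,4S)-4-bromo-3-chloro-N-methoxy-N,4-dimethyl-1-(trimethylsilyloxy)cyclohexane-1-carboxamide
Product: 23 (R)-1-[(1S,3S,4S)-4-bromo-3-chloro-4-methyl-1-(trimethylsilyloxy)cyclohexyl]-4-(tert-butyldimethylsilyloxy)-5-methylhex-5-en-1-one, via Grignard reagent 22 (not isolated)
Conditions: Mg, Et2O, rt (slow addition of 21); solution filtered from Mg, added to 13, THF, −20 → 0 °C; H2O/aq. NH4Cl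
Reagents that add atoms: none
Why: Grignard acylation through a Weinreb amide, whose magnesium-chelated tetrahedral adduct persists until work-up so that only one equivalent adds, while filtering off the metal and keeping the mixture cold spares the vicinal bromide/chloride pair, which magnesium metal or a warm organometallic would strip to the alkene.

Step 17
Reactants: 23 (R)-1-[(1S,3S,4S)-4-bromo-3-chloro-4-methyl-1-(trimethylsilyloxy)cyclohexyl]-4-(tert-butyldimethylsilyloxy)-5-methylhex-5-en-1-one
Product: 24 tert-butyl({(R)-6-[(1S,3S,4S)-4-bromo-3-chloro-4-methyl-1-(trimethylsilyloxy)cyclohexyl]-2-methylhepta-1,6-dien-3-yl}oxy)dimethylsilane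
Conditions: Cp2Ti(μ-Cl)(μ-CH2)AlMe2, pyridine, THF/toluene, −40 → 0 °C; aq. NaHCO3
Reagents that add atoms: Cp2Ti(μ-Cl)(μ-CH2)AlMe2, C[Al](C)C[Ti](Cl)(C1C=CC=C1)C1C=CC=C1
Why: Tebbe methylenation through the titanium methylidene and an oxatitanacyclobutane converts hindered α-oxygenated ketones without a basic ylide that could eliminate HBr.

Step 18
Reactants: 24 tert-butyl({(R)-6-[(1S,3S,4S)-4-bromo-3-chloro-4-methyl-1-(trimethylsilyloxy)cyclohexyl]-2-methylhepta-1,6-dien-3-yl}oxy)dimethylsilane
Product: 25 (R)-6-[(1S,3S,4S)-4-bromo-3-chloro-1-hydroxy-4-methylcyclohexyl]-2-methylhepta-1,6-dien-3-ol (CNP0197601.4)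
Conditions: HF·pyridine, pyridine, THF, 0 °C → rt
Reagents that add atoms: none
Why: Fluoride-driven cleavage of both silyl ethers in a pyridine-buffered medium avoids basic fluoride, which could eliminate the tertiary bromide, and strong acid, which could ionise the tertiary allylic alcohol.

## Compound list

1 | 2,2-dimethyl-1,3-dioxan-5-one | CC1(C)OCC(=O)CO1 | starting material
2 | potassium enolate of 1 (potassium 2,2-dimethyl-4H-1,3-dioxin-5-olate) | CC1(C)OCC([O-])=CO1.[K+] | intermediate
3 | 2,2-dimethyl-4H-1,3-dioxin-5-yl 4-methoxybenzoate | COc1ccc(cc1)C(=O)OC1=COC(C)(C)OC1 | intermediate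
4 | 2-(4-methoxybenzoyloxy)acrolein | C=C(OC(=O)c1ccc(OC)cc1)C=O | intermediate
5 | isoprene | C=CC(C)=C | starting material
6 | (S)-1-formyl-4-methylcyclohex-3-en-1-yl 4-methoxybenzoate | O=C[C@]1(OC(=O)c2ccc(OC)cc2)CCC(C)=CC1 | intermediate
7 | (S)-1-(4-methoxybenzoyloxy)-4-methylcyclohex-3-ene-1-carboxylic acid | OC(=O)[C@]1(OC(=O)c2ccc(OC)cc2)CCC(C)=CC1 | intermediate
8 | methyl (S)-1-(4-methoxybenzoyloxy)-4-methylcyclohex-3-ene-1-carboxylate | COC(=O)[C@]1(OC(=O)c2ccc(OC)cc2)CCC(C)=CC1 | intermediate
9 | methyl (S)-1-hydroxy-4-methylcyclohex-3-ene-1-carboxylate | COC(=O)[C@]1(O)CCC(C)=CC1 | intermediate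
10 | ClTi(OiPr)2 alkoxide of hydroxy ester 9 (titanium on the C1 oxygen, ester carbonyl chelating) | COC(=O)[C@]1(O[Ti](Cl)(OC(C)C)OC(C)C)CCC(C)=CC1 | intermediate
11 | methyl (1S,3S,4S)-4-bromo-3-chloro-1-hydroxy-4-methylcyclohexane-1-carboxylate (Cl cis to OH, Br trans to Cl) | COC(=O)[C@]1(O)CC[C@](C)(Br)[C@@H](Cl)C1 | intermediate
12 | (1S,3S,4S)-4-bromo-3-chloro-1-hydroxy-N-methoxy-N,4-dimethylcyclohexane-1-carboxamide | CON(C)C(=O)[C@]1(O)CC[C@](C)(Br)[C@@H](Cl)C1 | intermediate
13 | (1S,3S,4S)-4-bromo-3-chloro-N-methoxy-N,4-dimethyl-1-(trimethylsilyloxy)cyclohexane-1-carboxamide | CON(C)C(=O)[C@]1(O[Si](C)(C)C)CC[C@](C)(Br)[C@@H](Cl)C1 | intermediate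
14 | 3-(tert-butyldimethylsilyloxy)propanal | O=CCCO[Si](C)(C)C(C)(C)C | starting material
15 | isopropenylmagnesium bromide | C=C(C)[Mg]Br | starting material
16 | rac-5-(tert-butyldimethylsilyloxy)-2-methylpent-1-en-3-ol | C=C(C)C(O)CCO[Si](C)(C)C(C)(C)C | intermediate
17 | 5-(tert-butyldimethylsilyloxy)-2-methylpent-1-en-3-one | C=C(C)C(=O)CCO[Si](C)(C)C(C)(C)C | intermediate
18 | (R)-5-(tert-butyldimethylsilyloxy)-2-methylpent-1-en-3-ol | C=C(C)[C@H](O)CCO[Si](C)(C)C(C)(C)C | intermediate
19 | (R)-3,5-bis(tert-butyldimethylsilyloxy)-2-methylpent-1-ene | C=C(C)[C@H](O[Si](C)(C)C(C)(C)C)CCO[Si](C)(C)C(C)(C)C | intermediate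
20 | (R)-3-(tert-butyldimethylsilyloxy)-4-methylpent-4-en-1-ol | C=C(C)[C@H](O[Si](C)(C)C(C)(C)C)CCO | intermediate
21 | (R)-tert-butyl[(5-iodo-2-methylpent-1-en-3-yl)oxy]dimethylsilane | C=C(C)[C@H](O[Si](C)(C)C(C)(C)C)CCI | intermediate
22 | [(R)-3-(tert-butyldimethylsilyloxy)-4-methylpent-4-en-1-yl]magnesium iodide | C=C(C)[C@H](O[Si](C)(C)C(C)(C)C)CC[Mg]I | intermediate
23 | (R)-1-[(1S,3S,4S)-4-bromo-3-chloro-4-methyl-1-(trimethylsilyloxy)cyclohexyl]-4-(tert-butyldimethylsilyloxy)-5-methylhex-5-en-1-one | C=C(C)[C@H](O[Si](C)(C)C(C)(C)C)CCC(=O)[C@]1(O[Si](C)(C)C)CC[C@](C)(Br)[C@@H](Cl)C1 | intermediate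
24 | tert-butyl({(R)-6-[(1S,3S,4S)-4-bromo-3-chloro-4-methyl-1-(trimethylsilyloxy)cyclohexyl]-2-methylhepta-1,6-dien-3-yl}oxy)dimethylsilane | C=C(C)[C@H](O[Si](C)(C)C(C)(C)C)CCC(=C)[C@]1(O[Si](C)(C)C)CC[C@](C)(Br)[C@@H](Cl)C1 | intermediate
25 | (R)-6-[(1S,3S,4S)-4-bromo-3-chloro-1-hydroxy-4-methylcyclohexyl]-2-methylhepta-1,6-dien-3-ol (CNP0197601.4) | C=C(C)[C@H](O)CCC(=C)[C@]1(O)CC[C@](C)(Br)[C@@H](Cl)C1 | target

## Step count and risks

Total step count: 18. Longest linear sequence: 12 steps (steps 1 to 9, then 16 to 18); the side chain takes steps 10 to 15.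

**Step 7 (proposed new method).** Chloride transfer from titanium may lose to Markovnikov opening of the bromonium ion at tertiary C4, to transannular capture of that ion by the C1 oxygen, or to unselective bromonium formation and opening. A matched chiral tridentate Schiff base ligand on titanium could be tried first. The fallback uses established operations only and sets out from 9.
- Hydroxyl-directed epoxidation (VO(acac)2, tBuOOH, CH2Cl2) should give the epoxide cis to the C1 hydroxyl, methyl (1S,3S,4R)-3,4-epoxy-1-hydroxy-4-methylcyclohexane-1-carboxylate F1.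
- Opening with HBr (48% aq., CHCl3, 0 °C) at the tertiary carbon with inversion should give the trans-bromohydrin methyl (1S,3S,4S)-4-bromo-1,3-dihydroxy-4-methylcyclohexane-1-carboxylate F2, in which C4 already has its final configuration.
- Dess–Martin oxidation of the secondary hydroxyl should give the bromo ketone methyl (1S,4S)-4-bromo-1-hydroxy-4-methyl-3-oxocyclohexane-1-carboxylate F3.
- Evans–Saksena reduction (Me4NBH(OAc)3, MeCN/AcOH, −20 °C) delivers hydride from the face of the C1 hydroxyl and should give the 1,3-anti diol methyl (1S,3R,4S)-4-bromo-1,3-dihydroxy-4-methylcyclohexane-1-carboxylate F4.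
- Chlorination of the secondary hydroxyl with inversion (PPh3, N-chlorosuccinimide, THF) brings the sequence back to the route at 11.

**Step 16.** Attack of the organomagnesium on bromine with loss of chloride (reductive elimination to the cyclohexene), or base-induced loss of HBr, may outrun a slow addition to the hindered amide. The fallback sets out from 13 and replaces acyl substitution by aldehyde addition at low temperature.
- Reduction of the Weinreb amide with iBu2AlH (CH2Cl2, −78 °C) should give the aldehyde (1S,3S,4S)-4-bromo-3-chloro-4-methyl-1-(trimethylsilyloxy)cyclohexane-1-carbaldehyde F5.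
- Grignard reagent 22 is added at −78 °C, where the halides should be inert, to give the carbinol (4R)-1-[(1S,3S,4S)-4-bromo-3-chloro-4-methyl-1-(trimethylsilyloxy)cyclohexyl]-4-(tert-butyldimethylsilyloxy)-5-methylhex-5-en-1-ol F6 as a mixture of epimers at the new carbinol.
- Dess–Martin oxidation removes that centre and comes back to the route at 23.

**Step 8.** Loss of HBr under the basic magnesium amide, or stalling of the aminolysis at the hindered, alkoxide-flanked ester, may erode the bromochloride. The fallback sets out from 11 and separates hydrolysis from amide bond formation.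
- Saponification with LiOH (THF/H2O, 0 °C) should give the hydroxy acid (1S,3S,4S)-4-bromo-3-chloro-1-hydroxy-4-methylcyclohexane-1-carboxylic acid F7.
- Carbodiimide coupling with MeONHMe·HCl (EDC·HCl, HOBt, N-methylmorpholine, CH2Cl2, 0 °C → rt) comes back to the route at 12.

## Further compounds

F1 | step 7 | methyl (1S,3S,4R)-3,4-epoxy-1-hydroxy-4-methylcyclohexane-1-carboxylate (epoxide cis to the hydroxyl) | COC(=O)[C@]1(O)CC[C@@]2(C)O[C@H]2C1
F2 | step 7 | methyl (1S,3S,4S)-4-bromo-1,3-dihydroxy-4-methylcyclohexane-1-carboxylate | COC(=O)[C@]1(O)CC[C@](C)(Br)[C@@H](O)C1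
F3 | step 7 | methyl (1S,4S)-4-bromo-1-hydroxy-4-methyl-3-oxocyclohexane-1-carboxylate | COC(=O)[C@]1(O)CC[C@](C)(Br)C(=O)C1
F4 | step 7 | methyl (1S,3R,4S)-4-bromo-1,3-dihydroxy-4-methylcyclohexane-1-carboxylate | COC(=O)[C@]1(O)CC[C@](C)(Br)[C@H](O)C1
F5 | step 16 | (1S,3S,4S)-4-bromo-3-chloro-4-methyl-1-(trimethylsilyloxy)cyclohexane-1-carbaldehyde | O=C[C@]1(O[Si](C)(C)C)CC[C@](C)(Br)[C@@H](Cl)C1
F6 | step 16 | (4R)-1-[(1S,3S,4S)-4-bromo-3-chloro-4-methyl-1-(trimethylsilyloxy)cyclohexyl]-4-(tert-butyldimethylsilyloxy)-5-methylhex-5-en-1-ol (mixture of epimers at C1 of the chain) | C=C(C)[C@H](O[Si](C)(C)C(C)(C)C)CCC(O)[C@]1(O[Si](C)(C)C)CC[C@](C)(Br)[C@@H](Cl)C1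
F7 | step 8 | (1S,3S,4S)-4-bromo-3-chloro-1-hydroxy-4-methylcyclohexane-1-carboxylic acid | OC(=O)[C@]1(O)CC[C@](C)(Br)[C@@H](Cl)C1
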